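## Structural features

The target is (2S)-5,7-dihydroxy-6-(2,3-dihydroxybenzyl)flavanone: a chroman-4-one in which benzo ring A is fused to dihydropyranone ring C, C2 carries phenyl ring B, and C6 carries a catechol ring (ring D) through one methylene. Ring A is substituted at every position except C8, and the benzyl group must sit at C6, between the two hydroxyls, not at C8. C2 is the only stereocentre; it is benzylic, bonded to the ether oxygen O1 and β to the C4 carbonyl, and has no neighbouring stereocentre. The β-aryloxy ketone is the fragile element: base, and also strong Lewis acids that attack the benzylic C2–O1 bond, open ring C to the 2'-hydroxychalcone, and re-closure racemises C2. The catechol and the phloroglucinol-type ring A are in addition oxidisable and strongly nucleophilic once the phenols are free. The real difficulty is therefore not the carbon skeleton but setting C2 and keeping it through ring closure and through the release of four phenols. The key step uses the fact that O1 is an alkyl aryl ether between sp3 C2 and sp2 C8a: the C2–O1 bond can come intact from a chiral benzylic alcohol, and only O1–C8a is made, by O-arylation of a ring-A bromide. C4 is held as an alcohol during that step so that no β-hydroxy ketone meets the base.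

## Logic of the disconnections

18 to 17: four aryl O–CH2 acetal bonds are cut; they are protecting groups only. Four phenols cannot pass through organolithium, copper and periodinane steps. Acetal ethers fall to dilute protic acid, which leaves the β-aryloxy ketone and its benzylic C2–O1 bond alone, whereas methyl ethers would need boron tribromide on the finished flavanone. The demand is a solvolysis mild enough to keep ring C closed.

17 to 16: no skeletal bond is cut; the C4 carbonyl is traced back to a C4 carbinol. With C4 as an alcohol the chain is a plain 1,3-diol and the base-mediated ring closure has no retro-aldol or β-elimination pathway. The demand is an oxidation that is neither basic nor strongly acidic.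

16 to 15: the O1–C8a bond is cut. Ring C disappears, C2 becomes an ordinary benzylic carbinol and ring A becomes an aryl bromide. The demand is an intramolecular O-arylation that uses only the phenyl-bearing hydroxyl and does not touch either carbinol centre.

15 to 13, through 14: the C1–H bond is cut, returning the carbinol to the aryl ketone that an acylation delivers directly. The existing C3 hydroxyl directs the hydride, so one diastereomer should result. The demand is chelation-controlled syn delivery; it is not critical to the target, because this centre is oxidised again in step 11.

13 to 12: one O–Si bond. The silyl ether is needed only to mask the hydroxyl during the organolithium step. The demand is desilylation without β-elimination or retro-aldol cleavage.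

12 to 7 and 10, through 11: the C4–C4a aryl–carbonyl bond is cut. This is the most convergent cut, separating an achiral aromatic half from a three-carbon chiral unit. The only ring-A hydrogen of 7 lies between bromine and an acetal oxygen and is the most acidic site, and the N-methoxy-N-methylamide stops at the ketone. The demand is deprotonation without bromine–lithium exchange, without loss of lithium bromide and without attack on the diarylmethane CH2.

10 to 9 to 8: the Si–O bond and the amide C–N bond are cut. 8 is a chiral-pool ester that supplies C2 together with its oxygen. The demand is only that the β-hydroxy carbonyl unit is not cleaved.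

7 to 6 to 5: the protecting groups are exchanged; O–CH2 acetal bonds go back to phenols and these to O–CH3 bonds. Acetals would not survive the acid used to make 5 from 4, and methyl ethers cannot be removed safely at the end. The exchange is therefore placed on 5, which has no sensitive function. The demand is exhaustive ether cleavage without scission of the diarylmethane.

5 to 4 to 1 and 2, through 3: first the benzylic C–H bond (from C–OH), then the bond between the benzylic carbon and ring D are cut. 2 already carries both oxygens ortho and bromine para to the formyl carbon, which fixes the benzyl group at the future C6 and bromine at the future C8a. Ring D becomes the nucleophile by ortho-lithiation of 1. The demand is carbonyl addition faster than bromine–lithium exchange, followed by clean ionic deoxygenation.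

## Other disconnections considered

Alternative 1: The cut removes three bonds of ring C at once, C4a–C4, C4–C3 and O1–C2, leaving iodophenol A2, carbon monoxide and phenylacetylene A3. Forward, PdCl2(PPh3)2 and Et2NH would join A2, CO and A3 to an ortho-hydroxyaryl ynone, which should close in the 6-endo sense to flavone A1. An enantioselective reduction of the C2=C3 bond would then have to give 17.
- In its favour: three bonds and the ring form in one operation, the product is flat and robust, the acetal groups are tolerated, and C4 needs no oxidation-state detour. In ring-construction economy this alternative is the better plan.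
- Against it here: C2 would be created last, by 1,4-reduction of a vinylogous ester that is a poor acceptor and is shielded by the C5 acetal. That is far less secure than carrying a chiral-pool carbinol. Over-reduction at C4 and base-induced ring opening threaten the new centre, and 5-exo closure to the aurone skeleton competes.
- A2 needs one of three ring-A oxygens differentiated and an iodination at a crowded position, so it is no easier to reach than 7.
- Comparison: the alternative is shorter to the ring but weakest at the single stereocentre, which is where the target is demanding.

Alternative 2: The cut is O1–C8a together with C4–C4a, giving a ring-A aryne, released from silylaryl triflate A5, and hydroxy ester 8. Forward, CsF would unmask the aryne and the alkoxide of 8 would add at C8a, the carbon remote from the C5 acetal. The aryl anion at C4a would then acylate itself on the ester to give flavanone A4, which is identical with 17.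
- In its favour: it uses the same chiral-pool source, the same untouched C2–O bond and the same O1–C8a bond as the chosen plan, but makes two bonds in one step and reaches the ketone level directly. In step count after the fragments it is clearly the better.
- Against it here: A5 is a hexasubstituted benzene whose ortho-silyl triflate must be built regioselectively, a longer task than 7. The aryl anion can simply be protonated, giving the ether without ring closure, and the alkoxide of a β-hydroxy ester can fragment by retro-aldol.
- The product is a base-labile β-aryloxy ketone formed in the presence of fluoride and alkoxide, the conditions under which ring C opens and C2 racemises.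
- Comparison: the chosen plan spends three extra steps (reduction, coupling, oxidation) to keep every base-mediated event away from a β-oxygenated ketone.

Alternative 3: The cut is C2–C3. Diazoketone A7, an ortho-benzyloxyaryl diazomethyl ketone, would lose nitrogen under the enantiomer of Rh2(PTTL)4 that leads to the 2S configuration, and the divalent rhodium carbene would insert into a benzylic C–H bond of the ether to close ring C and set C2, giving flavanone A6.
- In its favour: ring C and the stereocentre arise in one catalytic step from an achiral precursor, no chiral starting material is needed, and a C–C bond is formed. In economy of the ring-forming event it is the equal or the better of the chosen plan.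
- Against it here: the acceptor-only carbene can attack the ether oxygen (oxonium ylide, then benzyl shift to a five-membered ring), insert into the C5 methoxy C–H bond on the other flank, or add to the benzyl ring. The configuration of C2 rests on catalyst control alone, and a diazo compound must be handled.
- A6 carries four methyl ethers, whose removal needs boron tribromide or a similar reagent on the finished flavanone, with the risk of opening ring C.
- Comparison: the chosen plan takes its stereocentre from the pool and ends with a mild acetal solvolysis, at the cost of length.

Key step: step 10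

Remark on the protecting groups: from compound 7 onward the four phenols are carried as methoxymethyl ethers rather than methyl ethers, so that the last step is a protic acetal solvolysis and not a boron tribromide treatment of the flavanone.

Remark on the descriptors: the syn open-chain diol is (1R,3S) and closes, with both C–O bonds intact, to the 2,4-trans flavan-4-ol (2S,4R). The S descriptor is the same in 8, 15 and 18 because the order O > phenyl > CH2 > H does not change.

Remark on the metalation: ring A is deprotonated with a lithium amide at low temperature, because TMPMgCl·LiCl is judged too weak a base for an arene that carries only bromine and ether groups.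

Remark on starting materials: 1, 2 and 8 are taken as commercial.

Step 1
Reactants: 1 veratrole (1,2-dimethoxybenzene); 2 4-bromo-2,6-dimethoxybenzaldehyde
Product: 4 racemic (4-bromo-2,6-dimethoxyphenyl)(2,3-dimethoxyphenyl)methanol, via 2,3-dimethoxyphenyllithium 3 (not isolated)
Conditions: 1, n-BuLi, TMEDA, THF, 0 °C to rt; then 2, THF, –78 °C; H2O
Reagents that add atoms: none
Why: Directed ortho-lithiation of veratrole occurs next to a methoxy group, and 1,2-addition of the aryllithium to the aldehyde at –78 °C should be much faster than bromine–lithium exchange with the aryl bromide. The carbinol centre is removed in step 2, so its configuration is immaterial.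

Step 2
Reactants: 4 racemic (4-bromo-2,6-dimethoxyphenyl)(2,3-dimethoxyphenyl)methanol
Product: 5 5-bromo-2-[(2,3-dimethoxyphenyl)methyl]-1,3-dimethoxybenzene
Conditions: Et3SiH, CF3CO2H, CH2Cl2, 0 °C to rt
Reagents that add atoms: none
Why: Ionic hydrogenation: the doubly benzylic cation is stabilised by ortho and para methoxy groups and is trapped by silane hydride. Methyl ethers and the aryl bromide are inert to these conditions.

Step 3
Reactants: 5 5-bromo-2-[(2,3-dimethoxyphenyl)methyl]-1,3-dimethoxybenzene
Product: 6 5-bromo-2-[(2,3-dihydroxyphenyl)methyl]benzene-1,3-diol
Conditions: BBr3 (6 equiv), CH2Cl2, –78 °C to rt; then MeOH, H2O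
Reagents that add atoms: none
Why: Lewis-acid cleavage of aryl methyl ethers through aryloxyboron bromides. It is placed here because 5 contains nothing but arenes, an aryl bromide and a methylene, so the harsh reagent meets no sensitive function.

Step 4
Reactants: 6 5-bromo-2-[(2,3-dihydroxyphenyl)methyl]benzene-1,3-diol
Product: 7 5-bromo-2-{[2,3-bis(methoxymethoxy)phenyl]methyl}-1,3-bis(methoxymethoxy)benzene
Conditions: NaH, DMF, 0 °C; MOMCl, 0 °C to rt
Reagents that add atoms: chloromethyl methyl ether (MOMCl), COCCl
Why: Williamson O-alkylation of the four phenoxides with a hard electrophile in a dipolar solvent should give O-alkylation only. The acetals are stable to every later base, to hydride and to fluoride.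

Step 5
Reactants: 8 methyl (3S)-3-hydroxy-3-phenylpropanoate
Product: 9 (3S)-3-hydroxy-N-methoxy-N-methyl-3-phenylpropanamide
Conditions: MeNH(OMe)·HCl, i-PrMgCl, THF, –20 to 0 °C
Reagents that add atoms: N,O-dimethylhydroxylamine hydrochloride, CNOC.Cl
Why: Aminolysis of the ester by the chloromagnesium amide made in the flask (Weinreb amide formation). The hydroxyl is carried as its magnesium alkoxide, and the carbinol centre is not involved.

Step 6
Reactants: 9 (3S)-3-hydroxy-N-methoxy-N-methyl-3-phenylpropanamide
Product: 10 (3S)-3-[(tert-butyldimethylsilyl)oxy]-N-methoxy-N-methyl-3-phenylpropanamide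
Conditions: TBSCl, imidazole, DMF, rt
Reagents that add atoms: tert-butyldimethylsilyl chloride (TBSCl), CC(C)(C)[Si](C)(C)Cl
Why: Standard silylation of a secondary alcohol. It removes the only acidic proton of the acylating partner, so one equivalent of aryllithium suffices in step 7.

Step 7
Reactants: 7 5-bromo-2-{[2,3-bis(methoxymethoxy)phenyl]methyl}-1,3-bis(methoxymethoxy)benzene; 10 (3S)-3-[(tert-butyldimethylsilyl)oxy]-N-methoxy-N-methyl-3-phenylpropanamide
Product: 12 (3S)-1-[6-bromo-3-{[2,3-bis(methoxymethoxy)phenyl]methyl}-2,4-bis(methoxymethoxy)phenyl]-3-[(tert-butyldimethylsilyl)oxy]-3-phenylpropan-1-one, via aryllithium 11 (not isolated)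
Conditions: 7, LiN(i-Pr)2 (LDA), THF, –78 °C; then 10, –78 to –40 °C; AcOH, then H2O
Reagents that add atoms: none
Why: Directed ortho-metalation with a lithium amide removes the ring-A proton flanked by bromine and an acetal oxygen, the two equivalent positions being the most acidic C–H bonds in 7; an amide base deprotonates where an alkyllithium would exchange bromine. The ortho-bromoaryllithium is kept at –78 °C to prevent loss of LiBr, and Weinreb acylation stops at the ketone because the tetrahedral chelate survives until the quench; C3 is not touched.

Step 8
Reactants: 12 (3S)-1-[6-bromo-3-{[2,3-bis(methoxymethoxy)phenyl]methyl}-2,4-bis(methoxymethoxy)phenyl]-3-[(tert-butyldimethylsilyl)oxy]-3-phenylpropan-1-one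
Product: 13 (3S)-1-[6-bromo-3-{[2,3-bis(methoxymethoxy)phenyl]methyl}-2,4-bis(methoxymethoxy)phenyl]-3-hydroxy-3-phenylpropan-1-one
Conditions: Bu4NF, AcOH (1:1), THF, 0 °C to rt
Reagents that add atoms: none
Why: Fluoride-induced desilylation; the acetic acid buffer protonates the alkoxide as it forms, so the β-hydroxy ketone should not see a base strong enough for β-elimination or retro-aldol cleavage. The acetals are inert to fluoride.

Step 9
Reactants: 13 (3S)-1-[6-bromo-3-{[2,3-bis(methoxymethoxy)phenyl]methyl}-2,4-bis(methoxymethoxy)phenyl]-3-hydroxy-3-phenylpropan-1-one
Product: 15 (1R,3S)-1-[6-bromo-3-{[2,3-bis(methoxymethoxy)phenyl]methyl}-2,4-bis(methoxymethoxy)phenyl]-3-phenylpropane-1,3-diol, via diethylboron chelate 14 (not isolated)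
Conditions: Et2BOMe, THF/MeOH 4:1, –78 °C; NaBH4, –78 °C; AcOH; MeOH co-evaporation
Reagents that add atoms: none
Why: Narasaka–Prasad reduction: the six-membered boron chelate places the C3 phenyl pseudo-equatorial and external hydride attacks axially, which should give the 1,3-syn diol, so C1 becomes R under control of the existing C3 centre. C1 is oxidised again in step 11 and is set only so that 15 and 16 are single compounds.

Step 10
Reactants: 15 (1R,3S)-1-[6-bromo-3-{[2,3-bis(methoxymethoxy)phenyl]methyl}-2,4-bis(methoxymethoxy)phenyl]-3-phenylpropane-1,3-diol
Product: 16 (2S,4R)-6-{[2,3-bis(methoxymethoxy)phenyl]methyl}-5,7-bis(methoxymethoxy)flavan-4-ol (2,4-trans)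
Conditions: CuI (10 mol%), 3,4,7,8-tetramethyl-1,10-phenanthroline (20 mol%), Cs2CO3 (2 equiv), degassed toluene (0.03 M), 110 °C
Reagents that add atoms: none
Why: Cs2CO3 deprotonates the C3 hydroxyl at copper to give a monovalent copper alkoxide ligated by the phenanthroline; the neighbouring C–Br bond adds oxidatively to give a trivalent aryl copper alkoxide in a six-membered metallacycle, and C–O reductive elimination forms O1–C8a and returns monovalent copper. The closest known reaction type is the Ullmann-type intramolecular O-arylation of 3-(2-bromoaryl)-1-arylpropan-1-ols to flavans and chromans. Ring C closes in the 6-exo mode at the sp2 carbon C8a, the breaking C–Br bond lying outside the new ring. No stereocentre is formed: C2 stays S because its C–O bond is never broken, C4 stays R as a spectator, and the syn diol therefore maps onto the 2,4-trans flavan-4-ol. The step needs selectivity between the two hydroxyls, which ring size secures, since the C1 hydroxyl could only close a four-membered benzoxete. It needs ring closure to outrun intermolecular etherification, which the tether and high dilution secure. It needs a substrate that tolerates hot carbonate, which is why C4 is an alcohol (no retro-aldol or β-elimination) and the phenols are base-stable acetals; the C–Br carbon is meta to both alkoxy groups and so is not deactivated by resonance. Oxygen is excluded so that copper does not oxidise the benzylic alcohols.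

Step 11
Reactants: 16 (2S,4R)-6-{[2,3-bis(methoxymethoxy)phenyl]methyl}-5,7-bis(methoxymethoxy)flavan-4-ol (2,4-trans)
Product: 17 (2S)-6-{[2,3-bis(methoxymethoxy)phenyl]methyl}-5,7-bis(methoxymethoxy)flavanone
Conditions: Dess–Martin periodinane, pyridine, CH2Cl2, 0 °C to rt
Reagents that add atoms: none
Why: Dess–Martin oxidation of a secondary benzylic alcohol proceeds by ligand exchange at iodine and loss of the carbinol hydrogen. The pyridine-buffered medium is neither basic enough to open ring C by retro-oxa-Michael reaction nor acidic enough to ionise the electron-rich benzylic alcohol, so C2 should be unaffected.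

Step 12
Reactants: 17 (2S)-6-{[2,3-bis(methoxymethoxy)phenyl]methyl}-5,7-bis(methoxymethoxy)flavanone
Product: 18 (2S)-6-[(2,3-dihydroxyphenyl)methyl]-5,7-dihydroxyflavanone (the target)
Conditions: HCl (3 M aq), MeOH, 45 °C
Reagents that add atoms: none
Why: Acid-catalysed acetal methanolysis: each protonated ArO–CH2OMe passes its methoxymethyl cation to methanol as dimethoxymethane, so no Lewis acid meets the benzylic C2–O1 bond. The β-aryloxy ketone is far more stable to dilute protic acid than to base, so C2 should keep its S configuration, and the large excess of methanol should intercept the oxocarbenium ion before the nucleophilic C8 can.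

## Compound list

1 | veratrole (1,2-dimethoxybenzene) | COc1ccccc1OC | starting material
2 | 4-bromo-2,6-dimethoxybenzaldehyde | COc1cc(Br)cc(OC)c1C=O | starting material
3 | 2,3-dimethoxyphenyllithium | [Li]c1cccc(OC)c1OC | intermediate
4 | racemic (4-bromo-2,6-dimethoxyphenyl)(2,3-dimethoxyphenyl)methanol | COc1cc(Br)cc(OC)c1C(O)c1cccc(OC)c1OC | intermediate
5 | 5-bromo-2-[(2,3-dimethoxyphenyl)methyl]-1,3-dimethoxybenzene | COc1cc(Br)cc(OC)c1Cc1cccc(OC)c1OC | intermediate
6 | 5-bromo-2-[(2,3-dihydroxyphenyl)methyl]benzene-1,3-diol | Oc1cc(Br)cc(O)c1Cc1cccc(O)c1O | intermediate
7 | 5-bromo-2-{[2,3-bis(methoxymethoxy)phenyl]methyl}-1,3-bis(methoxymethoxy)benzene | COCOc1cc(Br)cc(OCOC)c1Cc1cccc(OCOC)c1OCOC | intermediate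
8 | methyl (3S)-3-hydroxy-3-phenylpropanoate | COC(=O)C[C@@H](c1ccccc1)O | starting material
9 | (3S)-3-hydroxy-N-methoxy-N-methyl-3-phenylpropanamide | CON(C)C(=O)C[C@@H](c1ccccc1)O | intermediate
10 | (3S)-3-[(tert-butyldimethylsilyl)oxy]-N-methoxy-N-methyl-3-phenylpropanamide | CON(C)C(=O)C[C@@H](c1ccccc1)O[Si](C)(C)C(C)(C)C | intermediate
11 | [6-bromo-3-{[2,3-bis(methoxymethoxy)phenyl]methyl}-2,4-bis(methoxymethoxy)phenyl]lithium | [Li]c1c(Br)cc(OCOC)c(Cc2cccc(OCOC)c2OCOC)c1OCOC | intermediate
12 | (3S)-1-[6-bromo-3-{[2,3-bis(methoxymethoxy)phenyl]methyl}-2,4-bis(methoxymethoxy)phenyl]-3-[(tert-butyldimethylsilyl)oxy]-3-phenylpropan-1-one | O=C(C[C@@H](c1ccccc1)O[Si](C)(C)C(C)(C)C)c1c(Br)cc(OCOC)c(Cc2cccc(OCOC)c2OCOC)c1OCOC | intermediate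
13 | (3S)-1-[6-bromo-3-{[2,3-bis(methoxymethoxy)phenyl]methyl}-2,4-bis(methoxymethoxy)phenyl]-3-hydroxy-3-phenylpropan-1-one | O=C(C[C@@H](c1ccccc1)O)c1c(Br)cc(OCOC)c(Cc2cccc(OCOC)c2OCOC)c1OCOC | intermediate
14 | diethylboron chelate of 13 (alkoxide oxygen bound to boron, ketone oxygen coordinated; S at the phenyl carbinol) | CC[B-]1(CC)O[C@H](c2ccccc2)CC(=[O+]1)c1c(Br)cc(OCOC)c(Cc2cccc(OCOC)c2OCOC)c1OCOC | intermediate
15 | (1R,3S)-1-[6-bromo-3-{[2,3-bis(methoxymethoxy)phenyl]methyl}-2,4-bis(methoxymethoxy)phenyl]-3-phenylpropane-1,3-diol | Brc1cc(OCOC)c(Cc2cccc(OCOC)c2OCOC)c(OCOC)c1[C@H](O)C[C@@H](c1ccccc1)O | intermediate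
16 | (2S,4R)-6-{[2,3-bis(methoxymethoxy)phenyl]methyl}-5,7-bis(methoxymethoxy)flavan-4-ol | O[C@@H]1C[C@@H](c2ccccc2)Oc2cc(OCOC)c(Cc3cccc(OCOC)c3OCOC)c(OCOC)c21 | intermediate
17 | (2S)-6-{[2,3-bis(methoxymethoxy)phenyl]methyl}-5,7-bis(methoxymethoxy)flavanone | O=C1C[C@@H](c2ccccc2)Oc2cc(OCOC)c(Cc3cccc(OCOC)c3OCOC)c(OCOC)c21 | intermediate
18 | (2S)-6-[(2,3-dihydroxyphenyl)methyl]-5,7-dihydroxyflavanone | O=C1C[C@@H](c2ccccc2)Oc2cc(O)c(Cc3cccc(O)c3O)c(O)c21 | target

## Step count and least certain steps

Total: 12 steps. Longest linear sequence: 10 steps (steps 1 to 4, then 7 to 12); the chiral side chain takes two steps (5 and 6).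

Step 10 (key step). The most likely failure is slow turnover: the syn 1,3-diol can hold copper as a chelate, and a hindered secondary benzylic alkoxide is slow in C–O reductive elimination. Hydrodebromination and intermolecular etherification would then take over. The fallback is a metal-free elimination–addition that sets out from 15. Lithium 2,2,6,6-tetramethylpiperidide (LiTMP, about 3.5 equiv) in THF at –78 °C should deprotonate both hydroxyls and then the ring proton between bromine and the acetal oxygen. On warming, LiBr is lost and the aryne F1 forms. The tethered C3 alkoxide should add to the nearer aryne carbon, the future C8a, because the aryl anion then develops next to the acetal oxygen; protonation gives the product. The fallback comes back to the route at 16.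

Step 7. Three processes can divert it: deprotonation of the diarylmethane CH2 in place of the ring, loss of LiBr from 11 if the acylation is slow enough to require warming, and enolisation of 10 by the hindered aryllithium followed by β-elimination of the silyloxy group. The fallback generates the aryl metal by exchange, not by deprotonation, and sets out from 7. N-Iodosuccinimide in MeCN should iodinate the only free position of ring A (ortho to one acetal oxygen and para to the other, on the more activated ring) to give the aryl iodide F2. i-PrMgCl·LiCl in THF at –40 °C should then exchange iodine in preference to bromine to give the arylmagnesium chloride F3. F3 is acylated with 10 at –40 to 0 °C, a temperature range in which an ortho-bromoaryl Grignard reagent should not eliminate. The fallback comes back at 12.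

Step 8. The risk is base-triggered loss of the β-oxygen (β-elimination to the enone) or retro-aldol cleavage while fluoride removes silicon. The fallback avoids the silyl group altogether and sets out from 9. NaH (1 equiv) in THF converts 9 into the sodium alkoxide F4, which is added at –78 °C to 11 made from 7 as in step 7. The tetrahedral adduct carries the alkoxide until an acetic acid quench at low temperature, so the β-hydroxy ketone is released under non-basic conditions. The fallback comes back at 13 and makes steps 6 and 8 unnecessary.

Step 9. The ketone is flanked by bromine and an acetal oxygen, so formation of the boron chelate may be incomplete, with slow reduction or poor facial selectivity as the result. The fallback gives up diastereocontrol and sets out from 13. Plain NaBH4 in MeOH at 0 °C should give 15 together with its C1 epimer, the (1S,3S)-diol F5. The mixture is taken through step 10, where F5 should close to the 2,4-cis flavan-4-ol F6, and both alcohols converge in step 11 because C4 becomes sp2. The fallback comes back at 17.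

## Further compounds

F1 | step 10 | (1R,3S)-1-[3-{[2,3-bis(methoxymethoxy)phenyl]methyl}-2,4-bis(methoxymethoxy)-5,6-didehydrophenyl]-3-phenylpropane-1,3-diol (aryne, drawn as the free diol) | C1#CC(OCOC)=C(Cc2cccc(OCOC)c2OCOC)C(OCOC)=C1[C@H](O)C[C@@H](c1ccccc1)O
F2 | step 7 | 1-bromo-4-{[2,3-bis(methoxymethoxy)phenyl]methyl}-2-iodo-3,5-bis(methoxymethoxy)benzene | Ic1c(Br)cc(OCOC)c(Cc2cccc(OCOC)c2OCOC)c1OCOC
F3 | step 7 | [6-bromo-3-{[2,3-bis(methoxymethoxy)phenyl]methyl}-2,4-bis(methoxymethoxy)phenyl]magnesium chloride | Cl[Mg]c1c(Br)cc(OCOC)c(Cc2cccc(OCOC)c2OCOC)c1OCOC
F4 | step 8 | sodium (1S)-3-[methoxy(methyl)amino]-3-oxo-1-phenylpropan-1-olate | [Na+].[O-][C@H](c1ccccc1)CC(=O)N(C)OC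
F5 | step 9 | (1S,3S)-1-[6-bromo-3-{[2,3-bis(methoxymethoxy)phenyl]methyl}-2,4-bis(methoxymethoxy)phenyl]-3-phenylpropane-1,3-diol | Brc1cc(OCOC)c(Cc2cccc(OCOC)c2OCOC)c(OCOC)c1[C@@H](O)C[C@@H](c1ccccc1)O
F6 | step 9 | (2S,4S)-6-{[2,3-bis(methoxymethoxy)phenyl]methyl}-5,7-bis(methoxymethoxy)flavan-4-ol | O[C@H]1C[C@@H](c2ccccc2)Oc2cc(OCOC)c(Cc3cccc(OCOC)c3OCOC)c(OCOC)c21
A1 | alternative 1 | 6-{[2,3-bis(methoxymethoxy)phenyl]methyl}-5,7-bis(methoxymethoxy)flavone | O=c1cc(-c2ccccc2)oc2cc(OCOC)c(Cc3cccc(OCOC)c3OCOC)c(OCOC)c12
A2 | alternative 1 | 4-{[2,3-bis(methoxymethoxy)phenyl]methyl}-2-iodo-3,5-bis(methoxymethoxy)phenol | Oc1cc(OCOC)c(Cc2cccc(OCOC)c2OCOC)c(OCOC)c1I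
A3 | alternative 1 | phenylacetylene | C#Cc1ccccc1
A4 | alternative 2 | (2S)-6-{[2,3-bis(methoxymethoxy)phenyl]methyl}-5,7-bis(methoxymethoxy)flavanone (identical with 17) | O=C1C[C@@H](c2ccccc2)Oc2cc(OCOC)c(Cc3cccc(OCOC)c3OCOC)c(OCOC)c21
A5 | alternative 2 | 4-{[2,3-bis(methoxymethoxy)phenyl]methyl}-3,5-bis(methoxymethoxy)-2-(trimethylsilyl)phenyl trifluoromethanesulfonate | C[Si](C)(C)c1c(OS(=O)(=O)C(F)(F)F)cc(OCOC)c(Cc2cccc(OCOC)c2OCOC)c1OCOC
A6 | alternative 3 | (2S)-6-[(2,3-dimethoxyphenyl)methyl]-5,7-dimethoxyflavanone | O=C1C[C@@H](c2ccccc2)Oc2cc(OC)c(Cc3cccc(OC)c3OC)c(OC)c21
A7 | alternative 3 | 1-[6-(benzyloxy)-3-[(2,3-dimethoxyphenyl)methyl]-2,4-dimethoxyphenyl]-2-diazoethan-1-one | [N-]=[N+]=CC(=O)c1c(OCc2ccccc2)cc(OC)c(Cc2cccc(OC)c2OC)c1OC
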